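**Plan**

- Cuts, in retrosynthetic order: (i) the hydroxyquinone ring back to a resorcinol, by oxidation of its single free aromatic CH; (ii) the side-chain bond C1'–C2' (CH2 on the quaternary ring carbon C3 / allylic carbinol carbon) to a primary iodide and an α-methyl enal; (iii) C1' back into the cyclopropane CH2 of a bicyclo[4.1.0]heptan-2-one; (iv) the C3'=C4' alkene and the aryl–CH2 bond.
- Forward: the cyclohexanone ring is built first (Stork–Danheiser enone, CBS reduction, directed cyclopropanation, oxidation, iodide ring opening). The arene is elaborated separately from orcinol. The halves are joined by a cobalt/chromium-mediated reductive coupling of iodide with enal. Deacetylation and Teuber oxidation then create the quinone ring.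
- Enabling feature: C1' sits on the fully substituted C3 of the cyclohexanone, so its radical and its organochromium have no β-hydrogen to lose. It is γ to the ring C1=O, so it can be stored as a cyclopropyl ketone. C2' is an allylic carbinol carbon, i.e. the carbonyl carbon of an enal, and alkylchromium reagents take an aldehyde in the presence of the free ring ketone.
- Stereochemistry: C4 (with a temporary C1 carbinol) from catalyst-controlled CBS reduction of the racemic enone, keeping the cis diastereomer. Quaternary C3 from hydroxyl-directed cyclopropanation. C2 by equilibration. C2' from a chiral oxazoline–sulfonamide ligand on chromium. The E alkene from cross-metathesis.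

Key step: step 13

**Remarks on the chemistry (assumptions)**

- 3-Ethoxy-2-methylcyclohex-2-en-1-one (1) is taken as a catalogue compound; otherwise it is one step from 2-methylcyclohexane-1,3-dione (EtOH, TsOH).
- The 2S configuration next to the ring ketone is taken to be the more stable one (chair with three equatorial methyl groups and the C3 CH2 substituent axial), so it is set by equilibration.
- The (S)-ligand of step 13 is taken to direct attack to the Si face of the aldehyde; if a model aldehyde shows the opposite sense, the (R)-ligand is used.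
- Locants: ring C1 (C=O) to C6; side chain C1' (CH2 on C3) to C5' (CH2 on the arene).

**Route**

Step 1
Reactants: 1 3-ethoxy-2-methylcyclohex-2-en-1-one
Product: 3 (±)-3-ethoxy-2,6-dimethylcyclohex-2-en-1-one, via lithium dienolate 2 (not isolated)
Conditions: LDA, THF, −78 °C; MeI, −78 → 0 °C
Reagents that add atoms: iodomethane, CI
Why: Kinetic deprotonation of the vinylogous ester at the α' CH2 and SN2 methylation (first half of a Stork–Danheiser sequence) introduce the future C4 methyl group as a racemate.

Step 2
Reactants: 3 (±)-3-ethoxy-2,6-dimethylcyclohex-2-en-1-one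
Product: 5 (±)-2,3,4-trimethylcyclohex-2-en-1-one, via tertiary carbinol 4 (not isolated)
Conditions: MeLi, THF, −78 → 0 °C; then 1 M HCl, rt
Reagents that add atoms: methyllithium, [Li]C
Why: 1,2-Addition to the vinylogous ester carbonyl followed by acid-induced loss of water and hydrolysis of the enol ether (Stork–Danheiser transposition) gives the tetrasubstituted enone with the carbonyl moved to the former C3.

Step 3
Reactants: 5 (±)-2,3,4-trimethylcyclohex-2-en-1-one
Product: 6 (1R,4S)-2,3,4-trimethylcyclohex-2-en-1-ol
Conditions: (S)-Me-CBS oxazaborolidine (20 mol%), catecholborane, toluene, −78 °C; chromatography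
Reagents that add atoms: none
Why: CBS reduction under catalyst control: the oxazaborolidine distinguishes the alkenyl (large) from the CH2 (small) flank whatever the remote C4 configuration, so both enantiomers give the 1R carbinol and the 4S enone ends up as the cis alcohol, which is separated from the trans diastereomer (divergent reaction of a racemate).

Step 4
Reactants: 6 (1R,4S)-2,3,4-trimethylcyclohex-2-en-1-ol
Product: 7 (1S,2R,5S,6S)-1,5,6-trimethylbicyclo[4.1.0]heptan-2-ol
Conditions: Et2Zn, CH2I2, CH2Cl2, 0 °C → rt
Reagents that add atoms: diiodomethane, ICI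
Why: Hydroxyl-directed Simmons–Smith cyclopropanation (Furukawa variant): the zinc alkoxide delivers CH2 to the face of the OH group, which is also the face of the C4 methyl group, so the future quaternary carbon gets its CH2 cis and its methyl trans to that group.

Step 5
Reactants: 7 (1S,2R,5S,6S)-1,5,6-trimethylbicyclo[4.1.0]heptan-2-ol
Product: 8 (1S,5S,6S)-1,5,6-trimethylbicyclo[4.1.0]heptan-2-one
Conditions: (n-Pr4N)RuO4 (5 mol%), N-methylmorpholine N-oxide, 4 Å molecular sieves, CH2Cl2, rt
Reagents that add atoms: none
Why: Ley–Griffith oxidation converts the hindered secondary cyclopropylcarbinol into the ketone under neutral conditions that avoid cyclopropylcarbinyl cation rearrangement.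

Step 6
Reactants: 8 (1S,5S,6S)-1,5,6-trimethylbicyclo[4.1.0]heptan-2-one
Product: 10 (2S,3S,4S)-3-(iodomethyl)-2,3,4-trimethylcyclohexan-1-one, via silyl enol ether 9 (not isolated)
Conditions: Me3SiI, CH2Cl2, −40 → 0 °C; then 1 M HCl, THF, rt
Reagents that add atoms: iodotrimethylsilane, C[Si](C)(C)I
Why: Homoconjugate opening of the O-silylated cyclopropyl ketone by iodide: only the bond from the α-carbon to the CH2 overlaps with the carbonyl π system in this bicycle and the CH2 is the only cyclopropane carbon open to backside attack, so the iodomethyl group ends on C3, and acid hydrolysis with enol equilibration sets C2 as the more stable 2S epimer.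

Step 7
Reactants: 11 orcinol (5-methylbenzene-1,3-diol)
Product: 12 4-chloro-5-methylbenzene-1,3-diol
Conditions: SO2Cl2 (1.0 equiv), Et2O, 0 °C
Reagents that add atoms: sulfuryl chloride, O=S(=O)(Cl)Cl
Why: Electrophilic aromatic chlorination goes to the position ortho to one and para to the other hydroxyl group and not between them, as in the chlorination of resorcinol.

Step 8
Reactants: 12 4-chloro-5-methylbenzene-1,3-diol
Product: 13 2-chloro-1,5-bis(methoxymethoxy)-3-methylbenzene
Conditions: MOMCl, i-Pr2NEt, CH2Cl2, 0 °C → rt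
Reagents that add atoms: chloromethyl methyl ether, COCCl
Why: O-Alkylation to the bis-MOM ether installs the two directing groups needed for the metalation.

Step 9
Reactants: 13 2-chloro-1,5-bis(methoxymethoxy)-3-methylbenzene
Product: 15 2-chloro-3,5-bis(methoxymethoxy)-1-methyl-4-(prop-2-en-1-yl)benzene, via aryllithium 14 (not isolated)
Conditions: n-BuLi, THF, 0 °C; CuI (10 mol%), allyl bromide, −78 °C → rt
Reagents that add atoms: allyl bromide, C=CCBr
Why: Directed ortho-metalation at the CH flanked by both OMOM groups (not ortho to chlorine, so no aryne) followed by copper-catalysed SN2 allylation fixes the chain between the two oxygens.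

Step 10
Reactants: 15 2-chloro-3,5-bis(methoxymethoxy)-1-methyl-4-(prop-2-en-1-yl)benzene
Product: 16 4-chloro-5-methyl-2-(prop-2-en-1-yl)benzene-1,3-diol
Conditions: 3 M HCl, MeOH, 40 °C
Reagents that add atoms: none
Why: Acid-catalysed acetal exchange removes both MOM groups at a stage where the only alkene is a terminal allyl group that does not cyclise onto the phenol.

Step 11
Reactants: 16 4-chloro-5-methyl-2-(prop-2-en-1-yl)benzene-1,3-diol
Product: 17 4-chloro-5-methyl-2-(prop-2-en-1-yl)-1,3-phenylene diacetate
Conditions: Ac2O, pyridine, DMAP (cat.), CH2Cl2, rt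
Reagents that add atoms: acetic anhydride, CC(=O)OC(C)=O
Why: Acylation gives base-labile phenol protection, chosen because the late intermediates carry an acid-sensitive allylic alcohol next to an ortho-allyl phenol.

Step 12
Reactants: 17 4-chloro-5-methyl-2-(prop-2-en-1-yl)-1,3-phenylene diacetate
Product: 18 4-chloro-5-methyl-2-[(2E)-3-methyl-4-oxobut-2-en-1-yl]-1,3-phenylene diacetate
Conditions: methacrolein (5 equiv), second-generation Hoveyda–Grubbs catalyst RuCl2(H2IMes)(=CH-C6H4-2-O-i-Pr) (5 mol%), 1,4-benzoquinone (10 mol%), CH2Cl2, 40 °C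
Reagents that add atoms: methacrolein, CC(=C)C=O
Why: Olefin cross-metathesis of the terminal alkene with methacrolein gives the trisubstituted enal with the formyl group trans to the chain (E), and benzoquinone suppresses isomerisation of the allylarene.

Step 13
Reactants: 10 (2S,3S,4S)-3-(iodomethyl)-2,3,4-trimethylcyclohexan-1-one; 18 4-chloro-5-methyl-2-[(2E)-3-methyl-4-oxobut-2-en-1-yl]-1,3-phenylene diacetate
Product: 20 4-chloro-2-{(2E,4S)-4-hydroxy-3-methyl-5-[(1S,2S,6S)-1,2,6-trimethyl-3-oxocyclohexyl]pent-2-en-1-yl}-5-methyl-1,3-phenylene diacetate, via trimethylsilyl ether 19 (not isolated)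
Conditions: CrCl2 (20 mol%), (S)-oxazoline–sulfonamide ligand N-{2-[(4S)-4-isopropyl-4,5-dihydro-1,3-oxazol-2-yl]-6-methoxyphenyl}methanesulfonamide (22 mol%), 1,8-bis(dimethylamino)naphthalene (22 mol%), cobalt phthalocyanine Co(C32H16N8) (5 mol%), Mn powder, Me3SiCl, MeCN/DME, rt; then 1 M HCl, THF, 0 °C
Reagents that add atoms: none
Why: Monovalent cobalt (formed in situ from the phthalocyanine) takes the iodine of 10 to give an alkylcobalt whose weak Co–C bond releases the primary C1' radical, ligated divalent chromium captures it as a trivalent alkylchromium (radical–polar crossover, which reverses the polarity of the halide carbon), this adds 1,2 to the aldehyde of 18, Me3SiCl frees the chromium alkoxide as 19 and Mn returns chromium to the divalent state. The closest known reaction types are the cobalt-catalysed alkyl variant of the Nozaki–Hiyama–Kishi coupling of primary alkyl iodides with aldehydes and the catalytic asymmetric chromium-mediated couplings run with oxazoline–sulfonamide ligands. No ring is closed. The new C2' stereocentre (S, from Si-face attack) is set by the chiral ligand on chromium, since the nearest ring stereocentre is 1,3-related through a quaternary carbon and offers little bias. The step needs aldehyde-over-ketone and 1,2-over-1,4 selectivity and tolerance of the aryl chloride and aryl acetates, which follow from the aldehyde preference and low basicity of alkylchromium reagents, from the α-methyl group of the enal and from the absence of nickel. The quaternary C3 removes every β-hydride pathway for the radical, the alkylcobalt and the alkylchromium.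

Step 14
Reactants: 20 4-chloro-2-{(2E,4S)-4-hydroxy-3-methyl-5-[(1S,2S,6S)-1,2,6-trimethyl-3-oxocyclohexyl]pent-2-en-1-yl}-5-methyl-1,3-phenylene diacetate
Product: 21 (2S,3S,4S)-3-[(2S,3E)-5-(3-chloro-2,6-dihydroxy-4-methylphenyl)-2-hydroxy-3-methylpent-3-en-1-yl]-2,3,4-trimethylcyclohexan-1-one
Conditions: K2CO3, MeOH, argon, 0 °C → rt; aq. NH4Cl
Reagents that add atoms: none
Why: Base-mediated methanolysis (transesterification) removes both aryl acetates without acid, and the carbonate also equilibrates C2 of the cyclohexanone so that any 2R material converges on the more stable 2S epimer.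

Step 15
Reactants: 21 (2S,3S,4S)-3-[(2S,3E)-5-(3-chloro-2,6-dihydroxy-4-methylphenyl)-2-hydroxy-3-methylpent-3-en-1-yl]-2,3,4-trimethylcyclohexan-1-one
Product: 22 2-chloro-5-hydroxy-6-{(2E,4S)-4-hydroxy-3-methyl-5-[(1S,2S,6S)-1,2,6-trimethyl-3-oxocyclohexyl]pent-2-en-1-yl}-3-methylcyclohexa-2,5-diene-1,4-dione (CNP0469571.3)
Conditions: Fremy's salt ON(SO3K)2 (2.5 equiv), KH2PO4 buffer, acetone/H2O, 0 °C → rt
Reagents that add atoms: potassium nitrosodisulfonate, [K+].[K+].[O]N(S([O-])(=O)=O)S([O-])(=O)=O
Why: Teuber oxidation: the nitroxide abstracts a phenolic hydrogen and a second equivalent oxygenates the only free ring position (para to one OH, ortho to the other), which gives the 2-hydroxy-1,4-benzoquinone while the alcohol, ketone and alkene are inert.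

**Compound list**

1 | 3-ethoxy-2-methylcyclohex-2-en-1-one | CCOC1=C(C)C(=O)CCC1 | starting material
2 | lithium 5-ethoxy-6-methylcyclohexa-1,5-dien-1-olate | CCOC1=C(C)C(O[Li])=CCC1 | intermediate (not isolated)
3 | (±)-3-ethoxy-2,6-dimethylcyclohex-2-en-1-one (racemic) | CCOC1=C(C)C(=O)C(C)CC1 | intermediate
4 | 3-ethoxy-1,2,6-trimethylcyclohex-2-en-1-ol (racemic, both diastereomers) | CCOC1=C(C)C(C)(O)C(C)CC1 | intermediate (not isolated)
5 | (±)-2,3,4-trimethylcyclohex-2-en-1-one (racemic) | CC1CCC(=O)C(C)=C1C | intermediate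
6 | (1R,4S)-2,3,4-trimethylcyclohex-2-en-1-ol | C[C@H]1CC[C@@H](O)C(C)=C1C | intermediate
7 | (1S,2R,5S,6S)-1,5,6-trimethylbicyclo[4.1.0]heptan-2-ol | C[C@H]1CC[C@@H](O)[C@@]2(C)C[C@@]12C | intermediate
8 | (1S,5S,6S)-1,5,6-trimethylbicyclo[4.1.0]heptan-2-one | C[C@H]1CCC(=O)[C@@]2(C)C[C@@]12C | intermediate
9 | {[(3S,4S)-3-(iodomethyl)-2,3,4-trimethylcyclohex-1-en-1-yl]oxy}trimethylsilane | IC[C@]1(C)C(C)=C(O[Si](C)(C)C)CC[C@@H]1C | intermediate (not isolated)
10 | (2S,3S,4S)-3-(iodomethyl)-2,3,4-trimethylcyclohexan-1-one | IC[C@]1(C)[C@H](C)C(=O)CC[C@@H]1C | intermediate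
11 | orcinol (5-methylbenzene-1,3-diol) | Cc1cc(O)cc(O)c1 | starting material
12 | 4-chloro-5-methylbenzene-1,3-diol | Cc1cc(O)cc(O)c1Cl | intermediate
13 | 2-chloro-1,5-bis(methoxymethoxy)-3-methylbenzene | Cc1cc(OCOC)cc(OCOC)c1Cl | intermediate
14 | [3-chloro-2,6-bis(methoxymethoxy)-4-methylphenyl]lithium | Cc1cc(OCOC)c([Li])c(OCOC)c1Cl | intermediate (not isolated)
15 | 2-chloro-3,5-bis(methoxymethoxy)-1-methyl-4-(prop-2-en-1-yl)benzene | Cc1cc(OCOC)c(CC=C)c(OCOC)c1Cl | intermediate
16 | 4-chloro-5-methyl-2-(prop-2-en-1-yl)benzene-1,3-diol | Cc1cc(O)c(CC=C)c(O)c1Cl | intermediate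
17 | 4-chloro-5-methyl-2-(prop-2-en-1-yl)-1,3-phenylene diacetate | Cc1cc(OC(C)=O)c(CC=C)c(OC(C)=O)c1Cl | intermediate
18 | 4-chloro-5-methyl-2-[(2E)-3-methyl-4-oxobut-2-en-1-yl]-1,3-phenylene diacetate | Cc1cc(OC(C)=O)c(C/C=C(\C)C=O)c(OC(C)=O)c1Cl | intermediate
19 | trimethylsilyl ether of 20 at the C2' oxygen | Cc1cc(OC(C)=O)c(C/C=C(\C)[C@@H](O[Si](C)(C)C)C[C@]2(C)[C@H](C)C(=O)CC[C@@H]2C)c(OC(C)=O)c1Cl | intermediate (not isolated)
20 | 4-chloro-2-{(2E,4S)-4-hydroxy-3-methyl-5-[(1S,2S,6S)-1,2,6-trimethyl-3-oxocyclohexyl]pent-2-en-1-yl}-5-methyl-1,3-phenylene diacetate | Cc1cc(OC(C)=O)c(C/C=C(\C)[C@@H](O)C[C@]2(C)[C@H](C)C(=O)CC[C@@H]2C)c(OC(C)=O)c1Cl | intermediate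
21 | (2S,3S,4S)-3-[(2S,3E)-5-(3-chloro-2,6-dihydroxy-4-methylphenyl)-2-hydroxy-3-methylpent-3-en-1-yl]-2,3,4-trimethylcyclohexan-1-one | Cc1cc(O)c(C/C=C(\C)[C@@H](O)C[C@]2(C)[C@H](C)C(=O)CC[C@@H]2C)c(O)c1Cl | intermediate
22 | 2-chloro-5-hydroxy-6-{(2E,4S)-4-hydroxy-3-methyl-5-[(1S,2S,6S)-1,2,6-trimethyl-3-oxocyclohexyl]pent-2-en-1-yl}-3-methylcyclohexa-2,5-diene-1,4-dione | CC1=C(Cl)C(=O)C(C/C=C(\C)[C@@H](O)C[C@]2(C)[C@H](C)C(=O)CC[C@@H]2C)=C(O)C1=O | target

**Count and risks**

Total steps: 15. Longest linear sequence: 9 steps (steps 1–6 or 7–12, then 13–15).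

Steps most likely to fail:

1. Step 13. The hindered iodide may be slow to give its radical at cobalt, which lets reductive dimerisation of the enal compete, and facial control by the ligand at the α-branched enal may be poor. The fallback separates bond formation from stereocontrol. Enal 18 is oxidised (NaClO2, NaH2PO4, 2-methylbut-2-ene; Pinnick oxidation) to (2E)-4-[2,6-bis(acetyloxy)-3-chloro-4-methylphenyl]-2-methylbut-2-enoic acid F1. This is converted with 2,2'-dipyridyl disulfide and PPh3 into its S-pyridin-2-yl thioester F2. F2 and iodide 10 are joined by a nickel-catalysed reductive acyl cross-coupling (NiBr2(dtbbpy), Zr(Cp)2Cl2, Zn dust, DMI/EtOAc) to the enone 4-chloro-5-methyl-2-{(2E)-3-methyl-4-oxo-5-[(1S,2S,6S)-1,2,6-trimethyl-3-oxocyclohexyl]pent-2-en-1-yl}-1,3-phenylene diacetate F3. The enone carbonyl is then reduced with (R)-Me-CBS and catecholborane at −78 °C; the ring ketone, flanked by a methyl-bearing carbon next to the quaternary centre, should react much more slowly. This sets out from 18 and 10 and rejoins the route at 20.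

2. Step 6. Iodide may fail to attack the crowded CH2, so that the ring-fusion bond to the tertiary carbon breaks instead (ring expansion) or HI is lost; equilibration at C2 may also be incomplete. The fallback installs the one-carbon unit by a sigmatropic shift instead of a ring opening. Alcohol 6 is alkylated (KH, Bu3SnCH2I, THF) to tributyl({[(1R,4S)-2,3,4-trimethylcyclohex-2-en-1-yl]oxy}methyl)stannane F4. Tin–lithium exchange (n-BuLi, −78 °C) triggers a [2,3]-Wittig–Still rearrangement that delivers CH2OH to C3 on the face of the old C–O bond and gives [(1S,6S)-1,2,6-trimethylcyclohex-2-en-1-yl]methanol F5. I2, PPh3 and imidazole in toluene at 80 °C give (5S,6S)-6-(iodomethyl)-1,5,6-trimethylcyclohex-1-ene F6. Hydroboration–oxidation (BH3·THF, then NaBO3) gives (1S,2S,3S,4S)-3-(iodomethyl)-2,3,4-trimethylcyclohexan-1-ol F7; its configuration at C1 and C2 is of no consequence. Oxidation ((n-Pr4N)RuO4, N-methylmorpholine N-oxide) and acid equilibration then give the ketone. This sets out from 6 and rejoins the route at 10.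

3. Step 15. Oxidation of the electron-rich ring may be incomplete or go further (degradation of the hydroxyquinone, attack at the chlorine-bearing carbon). The fallback is an anionic autoxidation instead of a nitroxide oxidation: diacetate 20 is stirred with KOH in MeOH under O2, conditions that convert 2-substituted 5-alkylresorcinols into hydroxyquinones, so that acetate cleavage and oxidation of the resorcinolate occur in one flask. This sets out from 20 and arrives directly at 22, and makes no new compound.

**Further compounds**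

F1 | step 13 | (2E)-4-[2,6-bis(acetyloxy)-3-chloro-4-methylphenyl]-2-methylbut-2-enoic acid | Cc1cc(OC(C)=O)c(C/C=C(\C)C(O)=O)c(OC(C)=O)c1Cl
F2 | step 13 | S-pyridin-2-yl (2E)-4-[2,6-bis(acetyloxy)-3-chloro-4-methylphenyl]-2-methylbut-2-enethioate | Cc1cc(OC(C)=O)c(C/C=C(\C)C(=O)Sc2ccccn2)c(OC(C)=O)c1Cl
F3 | step 13 | 4-chloro-5-methyl-2-{(2E)-3-methyl-4-oxo-5-[(1S,2S,6S)-1,2,6-trimethyl-3-oxocyclohexyl]pent-2-en-1-yl}-1,3-phenylene diacetate | Cc1cc(OC(C)=O)c(C/C=C(\C)C(=O)C[C@]2(C)[C@H](C)C(=O)CC[C@@H]2C)c(OC(C)=O)c1Cl
F4 | step 6 | tributyl({[(1R,4S)-2,3,4-trimethylcyclohex-2-en-1-yl]oxy}methyl)stannane | C[C@H]1CC[C@@H](OC[Sn](CCCC)(CCCC)CCCC)C(C)=C1C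
F5 | step 6 | [(1S,6S)-1,2,6-trimethylcyclohex-2-en-1-yl]methanol | OC[C@]1(C)C(C)=CCC[C@@H]1C
F6 | step 6 | (5S,6S)-6-(iodomethyl)-1,5,6-trimethylcyclohex-1-ene | IC[C@]1(C)C(C)=CCC[C@@H]1C
F7 | step 6 | (1S,2S,3S,4S)-3-(iodomethyl)-2,3,4-trimethylcyclohexan-1-ol | IC[C@]1(C)[C@H](C)[C@@H](O)CC[C@@H]1C
F0 | step 15 | none | none
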